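The route cuts the bond between the benzylic CH2 (C-7) and the veratryl ring (ring A). C-7 is primary and lies two bonds from the methoxy-bearing quaternary carbon (C-3') of the dienone ring (ring B). A carboxyl group on C-7 therefore serves twice. As internal nucleophile it dearomatises a phenol by spirolactonisation and fixes C-3' relative to the C-8 methyl centre; in the key step it leaves as CO2. There a nickel/photoredox decarboxylative coupling joins the methoxy acid, which already holds ring B and both stereocentres, to 4-iodoveratrole and gives the target directly.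

Key step: step 6

Remark: ring A = veratryl ring; C-7 = benzylic CH2; C-8 = methyl-bearing CH; ring B = dienone ring with C-1' (allyl-bearing), C-2' (CH), C-3' (quaternary, OMe), C-4' (enol ether, OMe), C-5' (CH), C-6' (C=O). Salts that are only protonated on work-up are not numbered.

Step 1
Reactants: 1 4-bromo-3-methoxyphenol; 2 allyl bromide
Product: 3 1-bromo-2-methoxy-4-(prop-2-en-1-yloxy)benzene
Conditions: K2CO3, acetone, reflux
Reagents that add atoms: none
Why: Williamson ether synthesis on the phenoxide; the allyl ether protects the phenol for the Grignard step and is the source of the later C-allyl group.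

Step 2
Reactants: 3 1-bromo-2-methoxy-4-(prop-2-en-1-yloxy)benzene; 4 (4S)-4-methyloxetan-2-one
Product: 6 (3R)-3-[2-methoxy-4-(prop-2-en-1-yloxy)phenyl]butanoic acid, via arylmagnesium bromide 5 (not isolated)
Conditions: Mg, LiCl, THF, 25 °C; then CuBr·SMe2 (10 mol%), 4, THF–Me2S, −30 to 0 °C; aq. HCl
Reagents that add atoms: none
Why: Copper-catalysed SN2 opening of the strained β-lactone by the aryl Grignard reagent, in which the soft arylcopper species attacks the alkyl C–O carbon rather than the acyl carbon, and inversion there turns the 4S lactone centre into the 3R benzylic centre (C-8).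

Step 3
Reactants: 6 (3R)-3-[2-methoxy-4-(prop-2-en-1-yloxy)phenyl]butanoic acid
Product: 7 (3R)-3-[4-hydroxy-2-methoxy-5-(prop-2-en-1-yl)phenyl]butanoic acid
Conditions: N,N-diethylaniline, 190 °C
Reagents that add atoms: none
Why: Aromatic Claisen rearrangement ([3,3]-sigmatropic shift, then tautomerisation); the ortho position between the two oxygen substituents is shielded by the methoxy group, which the neighbouring sec-alkyl chain pushes toward it, so migration to C-5 should dominate, the basic solvent suppresses acid-induced cyclisation of the allylphenol, and C-8 is not touched.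

Step 4
Reactants: 7 (3R)-3-[4-hydroxy-2-methoxy-5-(prop-2-en-1-yl)phenyl]butanoic acid
Product: 8 (4R,5S)-6-methoxy-4-methyl-9-(prop-2-en-1-yl)-1-oxaspiro[4.5]deca-6,9-diene-2,8-dione
Conditions: PhI(OAc)2, MeCN, 0 °C
Reagents that add atoms: none
Why: Oxidative dearomatising spirolactonisation: the phenol is activated on the trivalent iodine reagent and the tethered carboxylate attacks the para carbon (5-exo), so oxygen arrives on the face that carries C-7; in the transition state the C-8 hydrogen, not the C-8 methyl, should sit beside the ortho methoxy group (allylic 1,3-strain), which sets the spiro carbon (C-3') as S relative to the existing R centre.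

Step 5
Reactants: 8 (4R,5S)-6-methoxy-4-methyl-9-(prop-2-en-1-yl)-1-oxaspiro[4.5]deca-6,9-diene-2,8-dione
Product: 11 (3R)-3-[(1S)-1,6-dimethoxy-4-oxo-3-(prop-2-en-1-yl)cyclohexa-2,5-dien-1-yl]butanoic acid, via lithium hydroxy carboxylate 9 (not isolated), via methoxy methyl ester 10 (not isolated)
Conditions: LiOH, THF–H2O, 0 °C; evaporate; NaH, MeI, DMF, 0 to 25 °C; then aq. LiOH, THF, 25 °C; aq. HCl to pH 4
Reagents that add atoms: lithium hydroxide ([Li+].[OH-]); iodomethane (CI)
Why: Saponification opens the lactone at the acyl carbon, so the C-3'–O bond and both stereocentres stay as they are; exhaustive Williamson methylation of the tertiary alkoxide and the carboxylate blocks relactonisation, and ester hydrolysis frees the acid.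

Step 6
Reactants: 11 (3R)-3-[(1S)-1,6-dimethoxy-4-oxo-3-(prop-2-en-1-yl)cyclohexa-2,5-dien-1-yl]butanoic acid; 12 4-iodo-1,2-dimethoxybenzene
Product: 13 (4S)-4-[(2R)-1-(3,4-dimethoxyphenyl)propan-2-yl]-4,5-dimethoxy-2-(prop-2-en-1-yl)cyclohexa-2,5-dien-1-one
Conditions: Ir[dF(CF3)ppy]2(dtbbpy)PF6 (2 mol%), NiCl2·DME (20 mol%), 4,4'-di-tert-butyl-2,2'-bipyridine (25 mol%), Cs2CO3, DMSO, 450 nm LEDs, 25 °C
Reagents that add atoms: none
Why: The carboxylate of 11 is oxidised by the excited iridium photocatalyst and loses CO2 to give the primary C-7 radical, while zerovalent nickel inserts into the C–I bond of 12; the aryl nickel species captures the radical, reductive elimination from trivalent nickel forms the C-7–aryl bond, and the reduced photocatalyst returns monovalent nickel to the zerovalent state. The closest known reaction type is the metallaphotoredox decarboxylative sp3–sp2 cross-coupling of aliphatic carboxylic acids with aryl halides. No ring is closed and no stereocentre is formed; C-8 is beta to the radical centre and C-3' one bond further, so both pass through unchanged. The step needs the radical to choose nickel over the allyl group, the ring alkenes and beta-scission of the C-8–C-3' bond; attack on ring B would have to be 4-exo or 5-endo, the allyl group is too remote, and the high nickel loading keeps the radical short-lived. The cross-conjugated dienone does not absorb at 450 nm and its triplet should lie above that of the photocatalyst, so it should survive the irradiation.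

Compound list
1 | 4-bromo-3-methoxyphenol | COc1cc(O)ccc1Br | starting material
2 | allyl bromide | C=CCBr | starting material
3 | 1-bromo-2-methoxy-4-(prop-2-en-1-yloxy)benzene | C=CCOc1ccc(Br)c(OC)c1 | intermediate
4 | (4S)-4-methyloxetan-2-one, (S)-β-butyrolactone | C[C@H]1CC(=O)O1 | starting material
5 | [2-methoxy-4-(prop-2-en-1-yloxy)phenyl]magnesium bromide | C=CCOc1ccc([Mg]Br)c(OC)c1 | intermediate (not isolated)
6 | (3R)-3-[2-methoxy-4-(prop-2-en-1-yloxy)phenyl]butanoic acid | C=CCOc1ccc([C@H](C)CC(=O)O)c(OC)c1 | intermediate
7 | (3R)-3-[4-hydroxy-2-methoxy-5-(prop-2-en-1-yl)phenyl]butanoic acid | C=CCc1cc([C@H](C)CC(=O)O)c(OC)cc1O | intermediate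
8 | (4R,5S)-6-methoxy-4-methyl-9-(prop-2-en-1-yl)-1-oxaspiro[4.5]deca-6,9-diene-2,8-dione | C=CCC1=C[C@@](OC(=O)C2)([C@@H]2C)C(OC)=CC1=O | intermediate
9 | lithium (3R)-3-[(1S)-1-hydroxy-6-methoxy-4-oxo-3-(prop-2-en-1-yl)cyclohexa-2,5-dien-1-yl]butanoate | C=CCC1=C[C@@](O)([C@H](C)CC(=O)[O-])C(OC)=CC1=O.[Li+] | intermediate (not isolated)
10 | methyl (3R)-3-[(1S)-1,6-dimethoxy-4-oxo-3-(prop-2-en-1-yl)cyclohexa-2,5-dien-1-yl]butanoate | C=CCC1=C[C@@](OC)([C@H](C)CC(=O)OC)C(OC)=CC1=O | intermediate (not isolated)
11 | (3R)-3-[(1S)-1,6-dimethoxy-4-oxo-3-(prop-2-en-1-yl)cyclohexa-2,5-dien-1-yl]butanoic acid | C=CCC1=C[C@@](OC)([C@H](C)CC(=O)O)C(OC)=CC1=O | intermediate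
12 | 4-iodo-1,2-dimethoxybenzene, 4-iodoveratrole | COc1ccc(I)cc1OC | starting material
13 | (4S)-4-[(2R)-1-(3,4-dimethoxyphenyl)propan-2-yl]-4,5-dimethoxy-2-(prop-2-en-1-yl)cyclohexa-2,5-dien-1-one | C=CCC1=C[C@@](OC)([C@H](C)Cc2ccc(OC)c(OC)c2)C(OC)=CC1=O | target

Total step count: 6
Longest linear sequence: 6 steps (from 1)

Steps most likely to fail

Step 6. The C-7 radical may fragment before nickel captures it: beta-scission of the C-8–C-3' bond would expel propene and re-aromatise ring B to a phenoxyl radical. Oxidative addition of the electron-rich aryl iodide is slow, and sensitised rearrangement of the dienone is a further loss channel. Fallback: move the coupling ahead of the dearomatisation, where the radical sits next to an arene and cannot fragment in this way. Setting out from 6, the same nickel/photoredox decarboxylative coupling with 12 should give 4-[(2R)-2-[2-methoxy-4-(prop-2-en-1-yloxy)phenyl]propyl]-1,2-dimethoxybenzene F1. Claisen rearrangement in N,N-diethylaniline at 190 °C should give 4-[(2R)-1-(3,4-dimethoxyphenyl)propan-2-yl]-5-methoxy-2-(prop-2-en-1-yl)phenol F2. Oxidation with PhI(OAc)2 in methanol at 0 °C returns to the route at 13. Without the tether, methanol is no longer delivered from the C-7 side, so facial selectivity is expected to be low and may favour the wrong epimer. The C-4 epimer (4R)-4-[(2R)-1-(3,4-dimethoxyphenyl)propan-2-yl]-4,5-dimethoxy-2-(prop-2-en-1-yl)cyclohexa-2,5-dien-1-one F3 would be removed by chromatography.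

Step 4. Facial discrimination in the spirolactonisation may be insufficient, because the bias between the ortho methoxy group and the ortho hydrogen is modest. Loss of the benzylic C-8 hydrogen to a quinone methide is a competing oxidation. Fallback: separate and recycle instead of relying on selectivity alone. The spiro epimer (4R,5R)-6-methoxy-4-methyl-9-(prop-2-en-1-yl)-1-oxaspiro[4.5]deca-6,9-diene-2,8-dione F4 is separated from 8 by chromatography. Treatment with Zn in acetic acid (reductive re-aromatisation with expulsion of the carboxylate) returns it to the route at 7 for another pass through step 4.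

Step 2. The aryl–metal may attack the acyl carbon of the lactone instead of the alkyl C–O carbon, displacement at the secondary carbon by the ortho-substituted aryl may be sluggish, and copper may promote loss of the allyl ether. Fallback: set C-8 by catalysis instead of from the chiral pool. Setting out from 3, palladium-catalysed borylation (bis(pinacolato)diboron, Pd(dppf)Cl2, KOAc, dioxane, 90 °C) should give 2-[2-methoxy-4-(prop-2-en-1-yloxy)phenyl]-4,4,5,5-tetramethyl-1,3,2-dioxaborolane F5. Rhodium-catalysed asymmetric conjugate addition to methyl (E)-but-2-enoate (Rh(acac)(C2H4)2, BINAP, KOH, dioxane–H2O) should give methyl (3R)-3-[2-methoxy-4-(prop-2-en-1-yloxy)phenyl]butanoate F6. The BINAP enantiomer, provisionally (S), is the one that delivers the aryl group to the face giving the 3R ester. Saponification with LiOH in THF–H2O, then aq. HCl, returns to the route at 6.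

Further compounds
F1 | step 6 | 4-[(2R)-2-[2-methoxy-4-(prop-2-en-1-yloxy)phenyl]propyl]-1,2-dimethoxybenzene | C=CCOc1ccc([C@H](C)Cc2ccc(OC)c(OC)c2)c(OC)c1
F2 | step 6 | 4-[(2R)-1-(3,4-dimethoxyphenyl)propan-2-yl]-5-methoxy-2-(prop-2-en-1-yl)phenol | C=CCc1cc([C@H](C)Cc2ccc(OC)c(OC)c2)c(OC)cc1O
F3 | step 6 | (4R)-4-[(2R)-1-(3,4-dimethoxyphenyl)propan-2-yl]-4,5-dimethoxy-2-(prop-2-en-1-yl)cyclohexa-2,5-dien-1-one | C=CCC1=C[C@](OC)([C@H](C)Cc2ccc(OC)c(OC)c2)C(OC)=CC1=O
F4 | step 4 | (4R,5R)-6-methoxy-4-methyl-9-(prop-2-en-1-yl)-1-oxaspiro[4.5]deca-6,9-diene-2,8-dione | C=CCC1=C[C@](OC(=O)C2)([C@@H]2C)C(OC)=CC1=O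
F5 | step 2 | 2-[2-methoxy-4-(prop-2-en-1-yloxy)phenyl]-4,4,5,5-tetramethyl-1,3,2-dioxaborolane | C=CCOc1ccc(B2OC(C)(C)C(C)(C)O2)c(OC)c1
F6 | step 2 | methyl (3R)-3-[2-methoxy-4-(prop-2-en-1-yloxy)phenyl]butanoate | C=CCOc1ccc([C@H](C)CC(=O)OC)c(OC)c1
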